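**Plan**

- Retrosynthesis: the aryl ether C11–O is cut first (7-hydroxycoumarin), then C9–H/C11–OH (hydroboration of a C9=C11 methylene that comes from a C9 ketone). Ring B is then cut at C6–C7 and C8–C9, which removes a propyne unit (C7, C8, C12) and leaves a cis-fused cyclobutanone made of C5, C6, C9 and C10.
- That cyclobutanone is cut at C6–C9 and C5–C10 into a keteniminium (C9=C10) and the C5=C6 vinyl group of one chain; the chain is cut at C3–C4 into 2-methylglutaric anhydride and a prenyl nucleophile.
- Enabling feature: C6 and C9 are 1,4 to each other in ring B and both hang from the cis junction C5(H)–C10(CH3) of ring A. The four atoms C5, C6, C9, C10 can therefore exist as a strained cyclobutanone whose C6–C9 bond is replaced by the C7=C8 unit.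
- Forward: acyclic chain → ring A together with the four-membered ring ([2+2]) → ring B by nickel-catalysed alkyne insertion that closes at C6–C7 → C11 by methylenation/hydroboration → unmasking of the C3 ketone and C7–H → Mitsunobu etherification.
- Stereochemistry: C5 and C10 are set together in the [2+2] (cis by ring size, absolute sense from a C2-symmetric pyrrolidine on the keteniminium nitrogen); C9 is set by hydroboration on the convex face of the cis-fused bicycle.

Key step: step 5

Numbering used throughout (target skeleton): ring A = C1, C2, C3 (C=O), C4 (two CH3), C5, C10 (CH3); ring B = C5, C6, C7, C8 (CH3 = C12), C9, C10; C11 = CH2O on C9.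
The enantiomer of the amine that induces the target configuration at C5/C10 in step 4 is fixed in a first screen, and the route is written for it.

**Route**

Step 1
Reactants: 1 3-methyloxane-2,6-dione (2-methylglutaric anhydride); 2 (3-methylbut-2-en-1-yl)magnesium chloride
Product: 3 2,6,6-trimethyl-5-oxooct-7-enoic acid (racemic)
Conditions: 2 added to 1, THF, −78 °C; aq. HCl
Reagents that add atoms: (3-methylbut-2-en-1-yl)magnesium chloride (2), CC(C)=CC[Mg]Cl
Why: Acylation of an allylic Grignard reagent, which reacts through its γ-carbon (SE2′), should open the anhydride at the carbonyl remote from the methyl branch and join C3 to the quaternary C4 with the C5=C6 vinyl group in place; the hindered keto-carboxylate should resist a second addition, and the C10 centre is of no consequence because it is planarised in step 4.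

Step 2
Reactants: 3 2,6,6-trimethyl-5-oxooct-7-enoic acid; 4 trans-2,5-dimethylpyrrolidine, used as whichever enantiomer delivers (1R,6S)-10 in step 4
Product: 6 1-(trans-2,5-dimethylpyrrolidin-1-yl)-2,6,6-trimethyloct-7-ene-1,5-dione (both C2 epimers), via acid chloride 5 (not isolated)
Conditions: (COCl)2, DMF (cat.), CH2Cl2, 0 °C to rt; then 4, Et3N, DMAP (cat.), CH2Cl2, 0 °C to rt
Reagents that add atoms: trans-2,5-dimethylpyrrolidine (4), CC1CCC(C)N1
Why: Amide formation through the acid chloride; the C2-symmetric amine removes the amide-rotamer problem and is the chiral controller of step 4, while the configuration at C10 is irrelevant here (both epimers are used).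

Step 3
Reactants: 6 1-(trans-2,5-dimethylpyrrolidin-1-yl)-2,6,6-trimethyloct-7-ene-1,5-dione
Product: 7 1-(trans-2,5-dimethylpyrrolidin-1-yl)-2-methyl-4-[2-(2-methylbut-3-en-2-yl)-1,3-dioxolan-2-yl]butan-1-one (both C2 epimers)
Conditions: (TMSOCH2)2, TMSOTf (cat.), CH2Cl2, −78 °C to −20 °C
Reagents that add atoms: 1,2-bis(trimethylsilyloxy)ethane, C[Si](C)(C)OCCO[Si](C)(C)C
Why: Ketalisation with the bis-silyl ether of ethylene glycol under silyl triflate catalysis is effective for hindered ketones and masks the C3 carbonyl, which would otherwise trap the keteniminium ion in step 4 and compete with C9 in step 6; amide and vinyl group are inert.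

Step 4
Reactants: 7 ketal amide
Product: 10 (1R,6S)-2,2,6-trimethylspiro[bicyclo[4.2.0]octane-3,2′-[1,3]dioxolan]-7-one, via keteniminium triflate 8 (not isolated), via cyclobutaniminium triflate 9 (not isolated)
Conditions: Tf2O, 2,6-di-tert-butyl-4-methylpyridine, ClCH2CH2Cl, −20 °C to 80 °C; then H2O, NaHCO3, 60 °C
Reagents that add atoms: water, O
Why: Intramolecular [2+2] cycloaddition of a keteniminium salt with an unactivated alkene: O-triflation and loss of triflic acid give 8, whose electrophilic central carbon (C9) bonds to the terminal vinyl carbon C6 while C10 bonds to C5, so that ring A and the cyclobutane form together; the four-membered ring can only be cis-fused, which fixes C5–H and C10–CH3 syn, the methyl groups of the C2-symmetric pyrrolidine shield one face of C10 and so decide the absolute sense, and hydrolysis of 9 releases the ketone and the amine.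

Step 5
Reactants: 10 cis-fused cyclobutanone; 11 trimethyl(prop-1-yn-1-yl)silane
Product: 12 cis-fused silyl enone (ring A: C3 ethylene ketal and 4,4-dimethyl; ring B: C9=O with C8–CH3 and C7–SiMe3 on the C7=C8 bond; C5–H and C10–CH3 syn)
Conditions: Ni(cod)2 (10 mol%), PCy3 (20 mol%), toluene, 100 °C
Reagents that add atoms: trimethyl(prop-1-yn-1-yl)silane (11), CC#C[Si](C)(C)C
Why: Zerovalent nickel bearing PCy3 couples the strained C9 carbonyl of 10 with alkyne 11 by oxidative cyclisation (C9–C8 bond, oxanickelacyclopentene); β-carbon elimination then cleaves the cyclobutanone bond C9–C6 with release of ring strain and restores the C9 ketone, and C(sp3)–C(sp2) reductive elimination from the seven-membered nickelacycle forms C6–C7. The closest known reaction type is the nickel-catalysed intermolecular insertion of alkynes into cyclobutanones, a formal [4+2] two-carbon ring expansion to cyclohex-2-enones. Ring B is the only ring closed, and it closes as a six-membered ring by this reductive elimination within the metallacycle, not by a nucleophilic or radical attack on C7. No stereocentre is created; C5 and C10 are not touched, so the cis junction from step 4 is carried into the bicycle. Two selectivities are needed: cleavage of C9–C6 and not C9–C10, which should follow because the primary C6 migrates to nickel far more readily than the quaternary C10, and the alkyne orientation, which silicon should secure by ending on the nickel-bound carbon so that the methyl-bearing carbon bonds to C9 (C8–CH3, C7–Si). The silyl group also holds back alkyne oligomerisation and is removed in step 8.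

Step 6
Reactants: 12 cis-fused silyl enone
Product: 13 cis-fused silyl diene (as 12 with C9=CH2 in place of C9=O)
Conditions: Cp2TiMe2, toluene, 70 °C, dark
Reagents that add atoms: dimethyltitanocene Cp2TiMe2, C[Ti](C)(C1C=CC=C1)C1C=CC=C1
Why: Petasis olefination: the small, non-basic titanium methylidene formed from Cp2TiMe2 on heating should methylenate the hindered C9 carbonyl (flanked by the quaternary C10 and the substituted C8) without enolisation or conjugate addition; ketal and vinylsilane are inert and no stereocentre is formed.

Step 7
Reactants: 13 cis-fused silyl diene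
Product: 15 cis-fused silyl ketal alcohol (C9–H syn to C10–CH3 and C5–H; C11–OH), via B-alkyl-9-BBN adduct 14 (not isolated)
Conditions: 9-BBN, THF, 0 °C to rt; then NaOH, H2O2, 0 °C
Reagents that add atoms: hydrogen peroxide, OO
Why: Hydroboration–oxidation: 9-BBN should add only to the terminal methylene of the diene (boron on C11; the tetrasubstituted vinylsilane is inert), and hydrogen should reach C9 from the convex β face because in either chair-type conformer the α face is blocked (by the axial C1 on C10 or by the syn-axial C4 with its methyl groups on C5), which places C9–H syn to C10–CH3 and C5–H; oxidation occurs with retention.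

Step 8
Reactants: 15 cis-fused silyl ketal alcohol
Product: 16 (4aS,5R,8aS)-5-(hydroxymethyl)-1,1,4a,6-tetramethyl-3,4,4a,5,8,8a-hexahydronaphthalen-2(1H)-one
Conditions: CF3CO2H, CH2Cl2, H2O, 0 °C to rt; aq. NaHCO3, MeOH
Reagents that add atoms: water, O
Why: Aqueous acid hydrolyses the dioxolane, and ipso-protonation of the vinylsilane at C7 gives a tertiary β-silyl cation at C8 that loses silicon (protodesilylation), so the double bond should stay at C7=C8 and no stereocentre is touched.

Step 9
Reactants: 16 keto alcohol; 17 7-hydroxy-2H-chromen-2-one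
Product: 18 7-{[(1R,4aS,8aS)-2,5,5,8a-tetramethyl-6-oxo-1,4,4a,5,6,7,8,8a-octahydronaphthalen-1-yl]methoxy}-2H-chromen-2-one
Conditions: PPh3, DIAD, THF, 0 °C to rt
Reagents that add atoms: 7-hydroxy-2H-chromen-2-one (17), O=c1ccc2ccc(O)cc2o1
Why: Mitsunobu etherification of the primary alcohol with the acidic phenol; C11 is not stereogenic and the ketone and the trisubstituted alkene are untouched.

**Compound list**

1 | 3-methyloxane-2,6-dione (2-methylglutaric anhydride, racemic) | CC1CCC(=O)OC1=O | starting material
2 | (3-methylbut-2-en-1-yl)magnesium chloride (prenylmagnesium chloride) | CC(C)=CC[Mg]Cl | starting material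
3 | 2,6,6-trimethyl-5-oxooct-7-enoic acid (racemic) | C=CC(C)(C)C(=O)CCC(C)C(O)=O | intermediate
4 | trans-2,5-dimethylpyrrolidine (one enantiomer; its two centres are drawn without configuration throughout, including in 6–9) | CC1CCC(C)N1 | starting material
5 | 2,6,6-trimethyl-5-oxooct-7-enoyl chloride (racemic, not isolated) | C=CC(C)(C)C(=O)CCC(C)C(Cl)=O | intermediate
6 | 1-(trans-2,5-dimethylpyrrolidin-1-yl)-2,6,6-trimethyloct-7-ene-1,5-dione (both C2 epimers) | C=CC(C)(C)C(=O)CCC(C)C(=O)N1C(C)CCC1C | intermediate
7 | 1-(trans-2,5-dimethylpyrrolidin-1-yl)-2-methyl-4-[2-(2-methylbut-3-en-2-yl)-1,3-dioxolan-2-yl]butan-1-one (both C2 epimers) | C=CC(C)(C)C1(CCC(C)C(=O)N2C(C)CCC2C)OCCO1 | intermediate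
8 | trans-2,5-dimethyl-1-{2-methyl-4-[2-(2-methylbut-3-en-2-yl)-1,3-dioxolan-2-yl]but-1-en-1-ylidene}pyrrolidin-1-ium triflate (keteniminium salt, not isolated) | C=CC(C)(C)C1(CCC(C)=C=[N+]2C(C)CCC2C)OCCO1.[O-]S(=O)(=O)C(F)(F)F | intermediate
9 | cyclobutaniminium triflate: the N-trans-2,5-dimethylpyrrolidinium ylidene derivative of 10 at C9, ring configuration as in 10 (not isolated) | CC1CCC(C)[N+]1=C1C[C@@H]2C(C)(C)C3(OCCO3)CC[C@]12C.[O-]S(=O)(=O)C(F)(F)F | intermediate
10 | (1R,6S)-2,2,6-trimethylspiro[bicyclo[4.2.0]octane-3,2′-[1,3]dioxolan]-7-one (cis-fused; C5–H and C10–CH3 syn) | O=C1C[C@@H]2C(C)(C)C3(OCCO3)CC[C@]12C | intermediate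
11 | trimethyl(prop-1-yn-1-yl)silane | CC#C[Si](C)(C)C | starting material
12 | cis-fused silyl enone: C3 ethylene ketal, 4,4-dimethyl, C10–CH3 and C5–H syn, C9=O, C8–CH3, C7–SiMe3, C7=C8; configuration at C5/C10 as in 10 | CC1=C([Si](C)(C)C)C[C@@H]2C(C)(C)C3(OCCO3)CC[C@]2(C)C1=O | intermediate
13 | cis-fused silyl diene: as 12 with C9=CH2 (C11) in place of C9=O | CC1=C([Si](C)(C)C)C[C@@H]2C(C)(C)C3(OCCO3)CC[C@]2(C)C1=C | intermediate
14 | B-alkyl-9-BBN adduct of 13: 9-borabicyclo[3.3.1]nonan-9-yl on C11, C9–H syn to C10–CH3 (not isolated) | CC1=C([Si](C)(C)C)C[C@@H]2C(C)(C)C3(OCCO3)CC[C@]2(C)[C@@H]1CB1C2CCCC1CCC2 | intermediate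
15 | cis-fused silyl ketal alcohol: as 13 with C9–H (syn to C10–CH3 and C5–H) and C11–OH | CC1=C([Si](C)(C)C)C[C@@H]2C(C)(C)C3(OCCO3)CC[C@]2(C)[C@@H]1CO | intermediate
16 | (4aS,5R,8aS)-5-(hydroxymethyl)-1,1,4a,6-tetramethyl-3,4,4a,5,8,8a-hexahydronaphthalen-2(1H)-one | CC1=CC[C@@H]2C(C)(C)C(=O)CC[C@]2(C)[C@@H]1CO | intermediate
17 | 7-hydroxy-2H-chromen-2-one (umbelliferone) | O=c1ccc2ccc(O)cc2o1 | starting material
18 | 7-{[(1R,4aS,8aS)-2,5,5,8a-tetramethyl-6-oxo-1,4,4a,5,6,7,8,8a-octahydronaphthalen-1-yl]methoxy}-2H-chromen-2-one | CC1=CC[C@@H]2C(C)(C)C(=O)CC[C@]2(C)[C@@H]1COc1ccc2ccc(=O)oc2c1 | target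

**Totals**

Total step count: 9. Longest linear sequence: 9 steps (1 → 18).

**Steps most likely to fail**

Step 5. Oxidative cyclisation at a carbonyl flanked by the quaternary C10 may be too slow, so that alkyne oligomerisation takes over, or β-carbon elimination or alkyne orientation may go the wrong way. The fallback sets out from 10 and comes back at 16, inserting the two ring-B carbons one at a time with classical chemistry. Ring expansion of 10 with diazomethane (Et2O/MeOH, 0 °C; the less substituted α-carbon C6 migrates) should give the cis-fused cyclopentanone F1 as the first homologue. A second homologation (Me3SiCHN2, Me3Al, CH2Cl2, −78 °C; then Bu4NF to remove silicon) should turn it into the cis-fused cyclohexanone F2 with the C9 carbonyl still next to C10. Methylation at C8, the only enolisable position (LiN(iPr)2, MeI, THF, −78 °C), should give the α-methyl ketone F3 as either C8 epimer. Dehydrogenation (IBX, DMSO, 70 °C) should convert it into the des-silyl enone F4 in which the C7=C8 bond is in place. Petasis olefination as in step 6 should give the des-silyl diene F5 and hydroboration–oxidation as in step 7 the des-silyl ketal alcohol F6 by the same facial argument. The conditions of step 8, which then only have to remove the ketal, convert F6 into 16.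

Step 4. Positive charge building up at C5 in the asynchronous cycloaddition may trigger fragmentation towards the neighbouring ketal carbon or a methyl shift from C4, the ketal may not survive triflic anhydride, and face control by the pyrrolidine may be incomplete. The fallback sets out from 3 and comes back at 10, using a neutral ketene and separating enantiomers in place of auxiliary control. Ketalisation of 3 as in step 3 followed by aqueous work-up should give the ketal acid F7 in racemic form. Oxalyl chloride in the presence of pyridine should convert it into the ketal acid chloride F8 without loss of the dioxolane. Triethylamine in refluxing toluene should generate the ketene F9 by dehydrochlorination, and thermal intramolecular ketene–alkene [2+2] cycloaddition should then give 10 together with its mirror image, the ent-cyclobutanone F10 which is removed by chromatography on a chiral stationary phase.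

Step 7. Facial discrimination at C9 in the hydroboration may be insufficient. The fallback sets out from 12 and comes back at 15, introducing C11 at the aldehyde oxidation level so that C9 is set by protonation and stays correctable. Wittig reaction of 12 with methoxymethylenetriphenylphosphorane (Ph3PCH2OMe chloride, KOtBu, THF) should give the dienyl methyl ether F11 as either alkene isomer. Mild hydrolysis (oxalic acid, wet THF, 0 °C; the dioxolane is kept) should protonate C9 from the convex face and give the C11 aldehyde F12 with C9–H syn to C10–CH3. The C9 epimers should be separable, and the unwanted one can be re-equilibrated by brief treatment with DBU, stopped before the double bond moves into conjugation. NaBH4 (MeOH, 0 °C) then reduces F12 to 15.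

**Further compounds**

F1 | step 5 | cis-fused cyclopentanone: one-carbon ring-expanded 10 (C9=O, C7H2, C6H2 in a five-membered ring) | O=C1CC[C@@H]2C(C)(C)C3(OCCO3)CC[C@]12C
F2 | step 5 | cis-fused cyclohexanone: C9=O, C8H2, C7H2, C6H2 in ring B, C3 ethylene ketal | O=C1CCC[C@@H]2C(C)(C)C3(OCCO3)CC[C@]12C
F3 | step 5 | α-methyl ketone: F2 with CH3 on C8 (either C8 epimer) | CC1CC[C@@H]2C(C)(C)C3(OCCO3)CC[C@]2(C)C1=O
F4 | step 5 | des-silyl enone: 12 with H in place of SiMe3 on C7 | CC1=CC[C@@H]2C(C)(C)C3(OCCO3)CC[C@]2(C)C1=O
F5 | step 5 | des-silyl diene: 13 with H in place of SiMe3 on C7 | CC1=CC[C@@H]2C(C)(C)C3(OCCO3)CC[C@]2(C)C1=C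
F6 | step 5 | des-silyl ketal alcohol: 15 with H in place of SiMe3 on C7 | CC1=CC[C@@H]2C(C)(C)C3(OCCO3)CC[C@]2(C)[C@@H]1CO
F7 | step 4 | 2-methyl-4-[2-(2-methylbut-3-en-2-yl)-1,3-dioxolan-2-yl]butanoic acid (racemic) | C=CC(C)(C)C1(CCC(C)C(O)=O)OCCO1
F8 | step 4 | 2-methyl-4-[2-(2-methylbut-3-en-2-yl)-1,3-dioxolan-2-yl]butanoyl chloride (racemic) | C=CC(C)(C)C1(CCC(C)C(Cl)=O)OCCO1
F9 | step 4 | 2-methyl-4-[2-(2-methylbut-3-en-2-yl)-1,3-dioxolan-2-yl]but-1-en-1-one (ketene) | C=CC(C)(C)C1(CCC(C)=C=O)OCCO1
F10 | step 4 | (1S,6R)-2,2,6-trimethylspiro[bicyclo[4.2.0]octane-3,2′-[1,3]dioxolan]-7-one (enantiomer of 10) | O=C1C[C@H]2C(C)(C)C3(OCCO3)CC[C@@]12C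
F11 | step 7 | dienyl methyl ether: 12 with C9=CH–OCH3 in place of C9=O (either alkene geometry) | CC1=C([Si](C)(C)C)C[C@@H]2C(C)(C)C3(OCCO3)CC[C@]2(C)C1=COC
F12 | step 7 | C11 aldehyde: 15 with CHO in place of CH2OH, C9–H syn to C10–CH3 | CC1=C([Si](C)(C)C)C[C@@H]2C(C)(C)C3(OCCO3)CC[C@]2(C)[C@@H]1C=O
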